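**Retrosynthetic overview**

- The strategy rests on the O1–C8a bond of each chromone, the ring A oxygen between the biaryl carbon C8 and the acyl-bearing C4a. Without these two oxygens the core is an unhindered, di-ortho-substituted 5,5'-dimer of a 2,4-dialkoxyacetophenone.
- The target comes from BCl3 cleavage of the 5-O-methyl and 7-O-isopropyl ethers of the biflavone, which comes from acid cyclodehydration of a bis(1,3-diketone), made by C-aroylation of the bis(2-hydroxyacetophenone) biaryl with 4-methoxybenzoyl chloride.
- That 2,2'-biphenol comes from a twofold ketone-directed C–H oxygenation (both C8a–O bonds) of 5,5'-diacetyl-2,2'-diisopropoxy-4,4'-dimethoxybiphenyl.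
- The biaryl comes from nickel-mediated homocoupling of the 5'-iodide of 4'-isopropoxy-2'-methoxyacetophenone, made from 2',4'-dihydroxyacetophenone by 4-O-isopropylation, 2-O-methylation and iodination.
- Ring order: rings A and B are bought; the biaryl bond joins the two rings A in step 4; the two pyranone rings C close together in step 7.

Key step: step 5

Remark: the target SMILES fixes no configuration at the C8–C8'' axis, so the route is planned for the racemic atropisomer; the molecule has no stereocentre.

**Step 1**
Reactants: 1 2',4'-dihydroxyacetophenone; 2 2-bromopropane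
Product: 3 2'-hydroxy-4'-isopropoxyacetophenone
Conditions: 2-bromopropane (1.2 equiv), K2CO3 (1.3 equiv), DMF, 60 °C
Reagents that add atoms: 2-bromopropane CC(C)Br
Why: Williamson etherification in which the 2'-hydroxyl, hydrogen-bonded to the carbonyl, is much less nucleophilic than the 4'-hydroxyl, so a slight excess of halide and base should alkylate the 4'-oxygen only.

**Step 2**
Reactants: 3 2'-hydroxy-4'-isopropoxyacetophenone; 4 iodomethane
Product: 5 4'-isopropoxy-2'-methoxyacetophenone
Conditions: MeI (2 equiv), K2CO3 (2 equiv), DMF, 45 °C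
Reagents that add atoms: iodomethane CI
Why: Williamson O-methylation of the chelated phenol, which an excess of the unhindered methyl iodide in a dipolar aprotic solvent should drive to completion.

**Step 3**
Reactants: 5 4'-isopropoxy-2'-methoxyacetophenone
Product: 6 5'-iodo-4'-isopropoxy-2'-methoxyacetophenone
Conditions: N-iodosuccinimide (1.05 equiv), CF3CO2H (cat.), MeCN, rt, dark
Reagents that add atoms: N-iodosuccinimide O=C1CCC(=O)N1I
Why: Electrophilic aromatic iodination that should go to C5', para to the methoxy and ortho to the isopropoxy group, because the equally activated C3' is shielded by two flanking alkoxy groups.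

**Step 4**
Reactants: 6 5'-iodo-4'-isopropoxy-2'-methoxyacetophenone (two molecules)
Product: 7 5,5'-diacetyl-2,2'-diisopropoxy-4,4'-dimethoxybiphenyl
Conditions: NiCl2(PPh3)2 (10 mol %), Zn dust (1.5 equiv), Et4NI (1 equiv), THF, 50 °C
Reagents that add atoms: none
Why: Nickel-catalysed reductive homocoupling of an aryl iodide, in which Zn reduces the divalent nickel precatalyst to zerovalent nickel, aryl ketones are tolerated and each ring brings only one ortho substituent to the new axis.

**Step 5**
Reactants: 7 5,5'-diacetyl-2,2'-diisopropoxy-4,4'-dimethoxybiphenyl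
Product: 9 3,3'-diacetyl-6,6'-diisopropoxy-4,4'-dimethoxybiphenyl-2,2'-diol, via bis(trifluoroacetate) 8 (not isolated)
Conditions: Pd(OAc)2 (20 mol %), K2S2O8 (5 equiv), CF3CO2H/(CF3CO)2O 9:1, 50 °C; then H2O
Reagents that add atoms: trifluoroacetic acid OC(=O)C(F)(F)F
Why: In trifluoroacetic acid Pd(OAc)2 becomes an electrophilic divalent palladium trifluoroacetate that binds the acetyl oxygen and metalates the only ortho C–H of each ring (concerted metalation–deprotonation) to a five-membered palladacycle, which persulfate oxidises to a tetravalent palladium trifluoroacetate; C–O reductive elimination then releases the aryl trifluoroacetate 8 and returns divalent palladium, and aqueous work-up hydrolyses 8 to 9. The closest known reaction type is the ketone-directed ortho C–H hydroxylation of aryl ketones with Pd(OAc)2 and K2S2O8 in CF3CO2H/(CF3CO)2O, here run twice on one molecule. No ring is closed and no stereocentre is made; the two new C–O bonds become the O1–C8a bonds of the later pyranone rings. The step needs oxygenation ortho to the acetyl group and not at the more nucleophilic carbon between the two alkoxy groups: chelation delivers palladium only to the ortho position, the other ortho position already carries the methoxy group, and that methoxy group should hold the carbonyl oxygen turned towards the C–H. The anhydride-containing acid keeps each new oxygen as an electron-poor trifluoroacetate, which should prevent over-oxidation and cyclisation onto the neighbouring ring. The open point is the rate of palladation beside the biaryl axis, which the twisted, only di-ortho-substituted axis should keep tolerable.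

**Step 6**
Reactants: 9 3,3'-diacetyl-6,6'-diisopropoxy-4,4'-dimethoxybiphenyl-2,2'-diol; 10 4-methoxybenzoyl chloride
Product: 11 1,1'-(2,2'-dihydroxy-6,6'-diisopropoxy-4,4'-dimethoxybiphenyl-3,3'-diyl)bis[3-(4-methoxyphenyl)propane-1,3-dione]
Conditions: LiN(SiMe3)2 (9 equiv), THF, –78 to –10 °C; 10 (2.2 equiv), –78 °C to rt; aq. HCl
Reagents that add atoms: 4-methoxybenzoyl chloride COc1ccc(C(=O)Cl)cc1
Why: Claisen-type C-acylation of the lithium phenoxide–enolate of each 2-hydroxyacetophenone unit (the direct variant of the Baker–Venkataraman construction), in which the hindered lithium phenoxide is a poor nucleophile and the excess base stores the product as its diketonate.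

**Step 7**
Reactants: 11 bis(1,3-diketone)
Product: 12 7,7''-diisopropoxy-5,5'',4',4'''-tetramethoxy-8,8''-biflavone
Conditions: p-TsOH·H2O (20 mol %), toluene, reflux, Dean–Stark
Reagents that add atoms: none
Why: Acid-catalysed cyclodehydration of an o-hydroxyaryl 1,3-diketone to a flavone, in which the only free hydroxyl of each ring adds to the aryl ketone carbon (six-membered closure through oxygen) and water is lost, so each pyranone can form in one sense only.

**Step 8**
Reactants: 12 7,7''-diisopropoxy-5,5'',4',4'''-tetramethoxy-8,8''-biflavone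
Product: 14 target, via tetrakis(dichloroboryl) ether 13 (not isolated)
Conditions: BCl3 (10 equiv), CH2Cl2, –78 to 0 °C; then H2O, 0 °C
Reagents that add atoms: none
Why: Lewis-acid ether cleavage in which BCl3 chelated by the C4 carbonyl cleaves the peri 5-O-methyl ether and chloride cleaves the secondary isopropyl ether, while the unchelated primary 4'-O-methyl ethers should be inert at or below 0 °C.

**Compound list**

1 | 2',4'-dihydroxyacetophenone | CC(=O)c1ccc(O)cc1O | starting material
2 | 2-bromopropane | CC(C)Br | starting material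
3 | 2'-hydroxy-4'-isopropoxyacetophenone | CC(=O)c1ccc(OC(C)C)cc1O | intermediate
4 | iodomethane | CI | starting material
5 | 4'-isopropoxy-2'-methoxyacetophenone | CC(=O)c1ccc(OC(C)C)cc1OC | intermediate
6 | 5'-iodo-4'-isopropoxy-2'-methoxyacetophenone | CC(=O)c1cc(I)c(OC(C)C)cc1OC | intermediate
7 | 5,5'-diacetyl-2,2'-diisopropoxy-4,4'-dimethoxybiphenyl | CC(=O)c1cc(-c2cc(C(C)=O)c(OC)cc2OC(C)C)c(OC(C)C)cc1OC | intermediate
8 | 3,3'-diacetyl-6,6'-diisopropoxy-4,4'-dimethoxybiphenyl-2,2'-diyl bis(trifluoroacetate) | CC(=O)c1c(OC(=O)C(F)(F)F)c(-c2c(OC(=O)C(F)(F)F)c(C(C)=O)c(OC)cc2OC(C)C)c(OC(C)C)cc1OC | intermediate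
9 | 3,3'-diacetyl-6,6'-diisopropoxy-4,4'-dimethoxybiphenyl-2,2'-diol | CC(=O)c1c(O)c(-c2c(O)c(C(C)=O)c(OC)cc2OC(C)C)c(OC(C)C)cc1OC | intermediate
10 | 4-methoxybenzoyl chloride | COc1ccc(C(=O)Cl)cc1 | starting material
11 | 1,1'-(2,2'-dihydroxy-6,6'-diisopropoxy-4,4'-dimethoxybiphenyl-3,3'-diyl)bis[3-(4-methoxyphenyl)propane-1,3-dione] | COc1ccc(C(=O)CC(=O)c2c(O)c(-c3c(O)c(C(=O)CC(=O)c4ccc(OC)cc4)c(OC)cc3OC(C)C)c(OC(C)C)cc2OC)cc1 | intermediate
12 | 7,7''-diisopropoxy-5,5'',4',4'''-tetramethoxy-8,8''-biflavone | COc1ccc(-c2cc(=O)c3c(OC)cc(OC(C)C)c(-c4c(OC(C)C)cc(OC)c5c(=O)cc(-c6ccc(OC)cc6)oc45)c3o2)cc1 | intermediate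
13 | 5,5'',7,7''-tetrakis(dichloroboryloxy)-4',4'''-dimethoxy-8,8''-biflavone | COc1ccc(-c2cc(=O)c3c(OB(Cl)Cl)cc(OB(Cl)Cl)c(-c4c(OB(Cl)Cl)cc(OB(Cl)Cl)c5c(=O)cc(-c6ccc(OC)cc6)oc45)c3o2)cc1 | intermediate
14 | 5,5'',7,7''-tetrahydroxy-4',4'''-dimethoxy-8,8''-biflavone | COc1ccc(-c2cc(=O)c3c(O)cc(O)c(-c4c(O)cc(O)c5c(=O)cc(-c6ccc(OC)cc6)oc45)c3o2)cc1 | target

**Step count and risks**

Total step count: 8. Longest linear sequence: 8 steps (1 to 14).

Steps most likely to fail:

1. Step 5. Palladation at a C–H flanked by the acetyl group and the twisted aryl ring may be slow, so that the reaction stops after one oxygenation. Persulfate may also oxidise the dialkoxyarene by one-electron pathways with attack at the carbon between the alkoxy groups, and the acid may remove an isopropyl group. Fallback, setting out from 5 and coming back at 9: the oxygen is introduced before the biaryl bond. The same ketone-directed oxygenation (Pd(OAc)2, K2S2O8, CF3CO2H/(CF3CO)2O, 50 °C) on monomer 5, whose only ortho C–H is unhindered, should give 2-acetyl-5-isopropoxy-3-methoxyphenyl trifluoroacetate F1, hydrolysed on work-up to 2'-hydroxy-4'-isopropoxy-6'-methoxyacetophenone F2. Iodination ortho to the chelated hydroxyl (N-iodosuccinimide, DMF, rt) should give 2'-hydroxy-3'-iodo-4'-isopropoxy-6'-methoxyacetophenone F3. Benzylation (BnBr, K2CO3, DMF, 60 °C) should give 2'-benzyloxy-3'-iodo-4'-isopropoxy-6'-methoxyacetophenone F4. Classical Ullmann coupling (activated Cu powder, DMF, 150 °C) should give 3,3'-diacetyl-2,2'-bis(benzyloxy)-6,6'-diisopropoxy-4,4'-dimethoxybiphenyl F5, and hydrogenolysis (H2, Pd/C, EtOAc, rt) should give 9.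

2. Step 6. The acid chloride may be used up by O-acylation of the phenoxide, by a second acylation of the diketonate or by the amide base, or only one of the two acetyl groups may react. Fallback, setting out from 9 and coming back at 12: a chalcone route. Claisen–Schmidt condensation of 9 with 4-methoxybenzaldehyde (KOH, EtOH, rt) should give (2E,2'E)-1,1'-(2,2'-dihydroxy-6,6'-diisopropoxy-4,4'-dimethoxybiphenyl-3,3'-diyl)bis[3-(4-methoxyphenyl)prop-2-en-1-one] F6. Oxidative cyclisation with catalytic iodine in DMSO at 130 °C should then give biflavone 12, so that steps 6 and 7 are both replaced.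

3. Step 4. Hydrodeiodination back to 5 may outrun the coupling, and the ortho isopropoxy group may slow aryl transfer between nickel centres. Fallback, setting out from 6 and coming back at 7: a cross-coupling of two halves. Miyaura borylation of one half of 6 (bis(pinacolato)diboron, PdCl2(dppf), KOAc, dioxane, 90 °C) should give 4'-isopropoxy-2'-methoxy-5'-(4,4,5,5-tetramethyl-1,3,2-dioxaborolan-2-yl)acetophenone F7. Suzuki–Miyaura coupling of F7 with the other half of 6 (Pd(PPh3)4, K2CO3, dioxane/H2O, 90 °C) should give 7.

**Further compounds**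

F1 | step 5 | 2-acetyl-5-isopropoxy-3-methoxyphenyl trifluoroacetate | CC(=O)c1c(OC(=O)C(F)(F)F)cc(OC(C)C)cc1OC
F2 | step 5 | 2'-hydroxy-4'-isopropoxy-6'-methoxyacetophenone | CC(=O)c1c(O)cc(OC(C)C)cc1OC
F3 | step 5 | 2'-hydroxy-3'-iodo-4'-isopropoxy-6'-methoxyacetophenone | CC(=O)c1c(O)c(I)c(OC(C)C)cc1OC
F4 | step 5 | 2'-benzyloxy-3'-iodo-4'-isopropoxy-6'-methoxyacetophenone | CC(=O)c1c(OCc2ccccc2)c(I)c(OC(C)C)cc1OC
F5 | step 5 | 3,3'-diacetyl-2,2'-bis(benzyloxy)-6,6'-diisopropoxy-4,4'-dimethoxybiphenyl | CC(=O)c1c(OCc2ccccc2)c(-c2c(OCc3ccccc3)c(C(C)=O)c(OC)cc2OC(C)C)c(OC(C)C)cc1OC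
F6 | step 6 | (2E,2'E)-1,1'-(2,2'-dihydroxy-6,6'-diisopropoxy-4,4'-dimethoxybiphenyl-3,3'-diyl)bis[3-(4-methoxyphenyl)prop-2-en-1-one] | COc1ccc(/C=C/C(=O)c2c(O)c(-c3c(O)c(C(=O)/C=C/c4ccc(OC)cc4)c(OC)cc3OC(C)C)c(OC(C)C)cc2OC)cc1
F7 | step 4 | 4'-isopropoxy-2'-methoxy-5'-(4,4,5,5-tetramethyl-1,3,2-dioxaborolan-2-yl)acetophenone | CC(=O)c1cc(B2OC(C)(C)C(C)(C)O2)c(OC(C)C)cc1OC
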